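**Retrosynthetic overview**

1. Testudinariol A ⇐ desilylation ⇐ two-directional copper-hydride syn-hydroalkylative cyclisation of a C2-symmetric bis(propargyl ether) bis(alkyl iodide). Both C4–C5 bonds, both tetrahydropyran rings and both (Z)-alkylidenes are formed last, in one operation.
2. Bis(propargyl ether) ⇐ double O-alkylation of a cyclopentyl carbinol (2 equiv) with 1,8-dibromoocta-2,6-diyne (from propargyl alcohol and oxirane).
3. Cyclopentanol rings (formed first) ⇐ nickel-catalysed alkylative cyclisation of an allenyl aldehyde with Me2Zn (OH cis to isopropenyl, trans to the side chain).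
4. Allenyl aldehyde ⇐ anti-selective Fráter–Seebach alkylation of an (R)-β-hydroxy ester (Blaise reaction, then Noyori hydrogenation) with 5-iodopenta-1,2-diene (Crabbé homologation of but-3-yn-1-ol).

Assumption: 4-methoxybenzyl alcohol and the silyl reagents are treated as protecting-group reagents, paraformaldehyde and Me2Zn as one-carbon reagents; PMB = 4-methoxybenzyl, TES = triethylsilyl, TBS = tert-butyldimethylsilyl, IPr = 1,3-bis(2,6-diisopropylphenyl)imidazol-2-ylidene.

**Route**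

Step 1
Reactants: 1 but-3-yn-1-ol
Product: 2 penta-3,4-dien-1-ol
Conditions: (CH2O)n (2.5 equiv), CuI (0.5 equiv), Cy2NH (1.8 equiv), 1,4-dioxane, reflux
Reagents that add atoms: formaldehyde (as paraformaldehyde), C=O
Why: Crabbé homologation (aminomethylation of the terminal alkyne, then copper-mediated hydride transfer and elimination) turns the terminal alkyne into the terminal allene and tolerates the free alcohol.

Step 2
Reactants: 2 penta-3,4-dien-1-ol
Product: 3 5-iodopenta-1,2-diene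
Conditions: I2, PPh3, imidazole, CH2Cl2, 0 °C → rt, dark
Reagents that add atoms: iodine, II
Why: Appel-type iodination replaces the primary hydroxyl by iodide under neutral conditions that leave the allene untouched.

Step 3
Reactants: 4 acrylonitrile
Product: 5 3-[(4-methoxybenzyl)oxy]propanenitrile
Conditions: 4-methoxybenzyl alcohol (1.0 equiv), NaH (5 mol %), THF, 0 °C → rt
Reagents that add atoms: 4-methoxybenzyl alcohol, COc1ccc(CO)cc1
Why: Base-catalysed oxa-Michael addition (cyanoethylation) of the alkoxide to acrylonitrile is fast and clean.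

Step 4
Reactants: 5 3-[(4-methoxybenzyl)oxy]propanenitrile; 6 ethyl bromoacetate
Product: 8 ethyl 5-[(4-methoxybenzyl)oxy]-3-oxopentanoate, via Blaise enamino ester 7 (not isolated)
Conditions: Zn dust (TMSCl-activated), THF, reflux, slow addition of 6 (1.6 equiv); then 1 M aq. HCl, rt
Reagents that add atoms: water, O
Why: Blaise reaction: the Reformatsky reagent adds to the nitrile and brief mild acid hydrolysis of the zinc enaminoate gives the β-keto ester without cleaving the PMB ether.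

Step 5
Reactants: 8 ethyl 5-[(4-methoxybenzyl)oxy]-3-oxopentanoate
Product: 9 ethyl (3R)-3-hydroxy-5-[(4-methoxybenzyl)oxy]pentanoate
Conditions: H2 (50 atm), RuCl2[(R)-BINAP] (0.5 mol %), EtOH, 60 °C
Reagents that add atoms: none
Why: Noyori asymmetric hydrogenation of a β-keto ester; the (R)-BINAP ruthenium catalyst gives the (3R)-alcohol (same facial sense as methyl acetoacetate to methyl (R)-3-hydroxybutanoate), which becomes the pyran C2 stereocentre.

Step 6
Reactants: 9 ethyl (3R)-3-hydroxy-5-[(4-methoxybenzyl)oxy]pentanoate; 3 5-iodopenta-1,2-diene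
Product: 10 ethyl (2R,3R)-3-hydroxy-5-[(4-methoxybenzyl)oxy]-2-(penta-3,4-dien-1-yl)pentanoate
Conditions: LDA (2.2 equiv), THF, −78 → −20 °C; then 3 (1.5 equiv), DMPU, −78 → −10 °C; aq. NH4Cl
Reagents that add atoms: none
Why: Fráter–Seebach alkylation: the chelated lithium alkoxide–enolate dianion is alkylated anti to the C3 substituent, setting the (2R) centre with the 2,3-anti relationship the target needs.

Step 7
Reactants: 10 ethyl (2R,3R)-3-hydroxy-5-[(4-methoxybenzyl)oxy]-2-(penta-3,4-dien-1-yl)pentanoate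
Product: 11 ethyl (2R,3R)-5-[(4-methoxybenzyl)oxy]-2-(penta-3,4-dien-1-yl)-3-[(triethylsilyl)oxy]pentanoate
Conditions: TESCl, imidazole, DMF, 0 °C → rt
Reagents that add atoms: chlorotriethylsilane, CC[Si](Cl)(CC)CC
Why: Standard silylation of a secondary alcohol; TES is chosen because it can later be removed in the presence of a hindered TBS ether.

Step 8
Reactants: 11 ethyl (2R,3R)-5-[(4-methoxybenzyl)oxy]-2-(penta-3,4-dien-1-yl)-3-[(triethylsilyl)oxy]pentanoate
Product: 12 (2R,3R)-5-[(4-methoxybenzyl)oxy]-2-(penta-3,4-dien-1-yl)-3-[(triethylsilyl)oxy]pentanal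
Conditions: DIBAL-H (1.15 equiv), CH2Cl2, −78 °C; MeOH, then aq. Rochelle salt
Reagents that add atoms: none
Why: Partial DIBAL reduction of the ester: the aluminium hemiacetal is stable at −78 °C and releases the aldehyde only on quench, so the α-stereocentre is not epimerised; the aldehyde is used directly.

Step 9
Reactants: 12 (2R,3R)-5-[(4-methoxybenzyl)oxy]-2-(penta-3,4-dien-1-yl)-3-[(triethylsilyl)oxy]pentanal
Product: 13 (1S,2R,5S)-5-{(1R)-3-[(4-methoxybenzyl)oxy]-1-[(triethylsilyl)oxy]propyl}-2-(prop-1-en-2-yl)cyclopentan-1-ol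
Conditions: Ni(COD)2 (10 mol %), Me2Zn (3 equiv), THF, 0 °C; aq. NH4Cl
Reagents that add atoms: dimethylzinc, C[Zn]C
Why: Nickel-catalysed alkylative cyclisation of an allenyl aldehyde with an organozinc: oxidative cyclisation at zerovalent nickel joins the aldehyde carbon to the proximal allene carbon, and methyl transfer from zinc with reductive elimination puts the methyl on the central allene carbon; the cis-fused metallacycle sets OH cis to isopropenyl (C1 S, C2 R) and the α-substituent sits pseudo-equatorial, trans to OH.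

Step 10
Reactants: 13 (1S,2R,5S)-5-{(1R)-3-[(4-methoxybenzyl)oxy]-1-[(triethylsilyl)oxy]propyl}-2-(prop-1-en-2-yl)cyclopentan-1-ol
Product: 15 (1R)-1-[(1R,2S,3R)-2-{[tert-butyl(dimethyl)silyl]oxy}-3-(prop-1-en-2-yl)cyclopentyl]-3-[(4-methoxybenzyl)oxy]propan-1-ol, via bis-silyl ether 14 (not isolated)
Conditions: TBSOTf (1.3 equiv), 2,6-lutidine (1.6 equiv), CH2Cl2, −78 → 0 °C; then MeOH, CSA (0.6 equiv), 0 °C
Reagents that add atoms: tert-butyldimethylsilyl trifluoromethanesulfonate, CC(C)(C)[Si](C)(C)OS(=O)(=O)C(F)(F)F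
Why: Silylation of the ring hydroxyl followed by selective acid methanolysis: the less hindered secondary TES ether is cleaved far faster than the doubly flanked secondary TBS ether, and the PMB ether is inert.

Step 11
Reactants: 16 prop-2-yn-1-ol
Product: 17 tert-butyldimethyl(prop-2-yn-1-yloxy)silane
Conditions: TBSCl, imidazole, CH2Cl2, 0 °C → rt
Reagents that add atoms: tert-butyldimethylsilyl chloride, CC(C)(C)[Si](C)(C)Cl
Why: Routine silyl protection of a primary alcohol.

Step 12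
Reactants: 17 tert-butyldimethyl(prop-2-yn-1-yloxy)silane; 18 oxirane
Product: 19 5-[(tert-butyldimethylsilyl)oxy]pent-3-yn-1-ol
Conditions: n-BuLi, THF, −78 °C; then oxirane (1.5 equiv), DMPU, −78 °C → rt; aq. NH4Cl
Reagents that add atoms: none
Why: SN2 ring opening of the unhindered epoxide by the lithium acetylide gives the homopropargylic alcohol.

Step 13
Reactants: 19 5-[(tert-butyldimethylsilyl)oxy]pent-3-yn-1-ol
Product: 20 tert-butyl[(5-iodopent-2-yn-1-yl)oxy]dimethylsilane
Conditions: I2, PPh3, imidazole, CH2Cl2, 0 °C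
Reagents that add atoms: iodine, II
Why: Appel-type iodination of the primary alcohol; the imidazole buffer protects the silyl ether.

Step 14
Reactants: 17 tert-butyldimethyl(prop-2-yn-1-yloxy)silane; 20 tert-butyl[(5-iodopent-2-yn-1-yl)oxy]dimethylsilane
Product: 21 1,8-bis[(tert-butyldimethylsilyl)oxy]octa-2,6-diyne
Conditions: 17 (1.2 equiv), n-BuLi, THF, −78 °C; then 20, DMPU, −78 °C → rt
Reagents that add atoms: none
Why: SN2 alkylation of the lithium acetylide with the primary iodide in a dipolar cosolvent builds the 1,5-diyne.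

Step 15
Reactants: 21 1,8-bis[(tert-butyldimethylsilyl)oxy]octa-2,6-diyne
Product: 22 1,8-dibromoocta-2,6-diyne
Conditions: PPh3 (2.4 equiv), Br2 (2.4 equiv), CH2Cl2, 0 °C (gives Ph3PBr2); then 21, 0 °C → rt
Reagents that add atoms: dibromotriphenylphosphorane (made from PPh3 and Br2), BrP(Br)(c1ccccc1)(c1ccccc1)c1ccccc1
Why: Ph3PBr2 converts primary silyl ethers directly into bromides through an oxyphosphonium intermediate; the reagent is preformed so no free bromine meets the alkynes.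

Step 16
Reactants: 15 (1R)-1-[(1R,2S,3R)-2-{[tert-butyl(dimethyl)silyl]oxy}-3-(prop-1-en-2-yl)cyclopentyl]-3-[(4-methoxybenzyl)oxy]propan-1-ol (2.2 equiv); 22 1,8-dibromoocta-2,6-diyne (1.0 equiv)
Product: 23 1,8-bis{(1R)-1-[(1R,2S,3R)-2-{[tert-butyl(dimethyl)silyl]oxy}-3-(prop-1-en-2-yl)cyclopentyl]-3-[(4-methoxybenzyl)oxy]propoxy}octa-2,6-diyne
Conditions: NaH (2.4 equiv), THF, 0 °C; then 22, Bu4NI (0.2 equiv), 0 °C → rt
Reagents that add atoms: none
Why: Double Williamson etherification: the sodium alkoxide displaces both reactive primary propargylic bromides by SN2; the carbinol C–O bond is not broken, so its configuration is kept, and THF at low temperature limits silyl migration.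

Step 17
Reactants: 23 bis(PMB ether)
Product: 24 3,3'-[octa-2,6-diyne-1,8-diylbis(oxy)]bis{(3R)-3-[(1R,2S,3R)-2-{[tert-butyl(dimethyl)silyl]oxy}-3-(prop-1-en-2-yl)cyclopentyl]propan-1-ol}
Conditions: DDQ (2.6 equiv), CH2Cl2/pH 7 buffer (10:1), 0 °C
Reagents that add atoms: none
Why: Oxidative PMB cleavage by DDQ (hydride abstraction, then hydrolysis of the oxocarbenium ion) is selective for the electron-rich benzyl ether over propargyl ethers, alkenes and TBS ethers.

Step 18
Reactants: 24 diol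
Product: 25 1,8-bis{(1R)-1-[(1R,2S,3R)-2-{[tert-butyl(dimethyl)silyl]oxy}-3-(prop-1-en-2-yl)cyclopentyl]-3-iodopropoxy}octa-2,6-diyne
Conditions: I2 (2.6 equiv), PPh3 (2.6 equiv), imidazole (5 equiv), CH2Cl2, 0 °C → rt
Reagents that add atoms: iodine, II
Why: Appel-type iodination of both primary alcohols under buffered neutral conditions.

Step 19
Reactants: 25 bis(propargyl ether) bis(alkyl iodide)
Product: 26 (3Z,3'Z)-3,3'-(butane-1,4-diylidene)bis{(6R)-6-[(1R,2S,3R)-2-{[tert-butyl(dimethyl)silyl]oxy}-3-(prop-1-en-2-yl)cyclopentyl]oxane}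
Conditions: (IPr)CuCl (20 mol %), NaOtBu (20 mol %), (EtO)3SiH (3 equiv), CsF (3 equiv), 1,4-dioxane (0.02 M), 45 °C
Reagents that add atoms: none
Why: Proposed new method: a copper-hydride-catalysed intramolecular syn-hydroalkylation of an unactivated dialkyl alkyne, run in two directions. (IPr)CuH adds syn across each alkyne with copper on the carbon next to the propargylic oxygen (inductive stabilisation, and the only regioisomer that can close a six-membered ring). The alkenylcopper then displaces the tethered primary iodide (6-exo-tet) with retention, so H ends up cis to ring C4 and the central chain cis to the OCH2, giving the (Z)-alkylidene, and CsF with the silane regenerates CuH. The closest known reactions are the intermolecular copper-hydride hydroalkylation of alkynes with alkyl triflates and the copper–boryl intramolecular alkylboration of alkynes bearing alkyl halides.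

Step 20
Reactants: 26 bis-TBS ether of testudinariol A
Product: 27 testudinariol A, (1S,2R,5S)-2-(prop-1-en-2-yl)-5-[(2R,5Z)-5-{4-[(3Z,6R)-6-[(1S,2S,3R)-2-hydroxy-3-(prop-1-en-2-yl)cyclopentyl]oxan-3-ylidene]butylidene}oxan-2-yl]cyclopentan-1-ol
Conditions: TBAF (4 equiv), THF, 50 °C
Reagents that add atoms: none
Why: Fluoride-mediated desilylation is neutral and leaves the allylic ethers, the exocyclic alkenes and the isopropenyl groups untouched.

**Compound list**

1 | but-3-yn-1-ol | C#CCCO | starting material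
2 | penta-3,4-dien-1-ol | C=C=CCCO | intermediate
3 | 5-iodopenta-1,2-diene | C=C=CCCI | intermediate
4 | acrylonitrile | C=CC#N | starting material
5 | 3-[(4-methoxybenzyl)oxy]propanenitrile | N#CCCOCc1ccc(OC)cc1 | intermediate
6 | ethyl bromoacetate | CCOC(=O)CBr | starting material
7 | ethyl (2Z)-3-amino-5-[(4-methoxybenzyl)oxy]pent-2-enoate (Blaise enamino ester, present as its N-bromozinc derivative) | CCOC(=O)/C=C(\N)CCOCc1ccc(OC)cc1 | intermediate (not isolated)
8 | ethyl 5-[(4-methoxybenzyl)oxy]-3-oxopentanoate | CCOC(=O)CC(=O)CCOCc1ccc(OC)cc1 | intermediate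
9 | ethyl (3R)-3-hydroxy-5-[(4-methoxybenzyl)oxy]pentanoate | CCOC(=O)C[C@H](O)CCOCc1ccc(OC)cc1 | intermediate
10 | ethyl (2R,3R)-3-hydroxy-5-[(4-methoxybenzyl)oxy]-2-(penta-3,4-dien-1-yl)pentanoate | C=C=CCC[C@H]([C@H](O)CCOCc1ccc(OC)cc1)C(=O)OCC | intermediate
11 | ethyl (2R,3R)-5-[(4-methoxybenzyl)oxy]-2-(penta-3,4-dien-1-yl)-3-[(triethylsilyl)oxy]pentanoate | C=C=CCC[C@H]([C@H](O[Si](CC)(CC)CC)CCOCc1ccc(OC)cc1)C(=O)OCC | intermediate
12 | (2R,3R)-5-[(4-methoxybenzyl)oxy]-2-(penta-3,4-dien-1-yl)-3-[(triethylsilyl)oxy]pentanal | C=C=CCC[C@H]([C@H](O[Si](CC)(CC)CC)CCOCc1ccc(OC)cc1)C=O | intermediate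
13 | (1S,2R,5S)-5-{(1R)-3-[(4-methoxybenzyl)oxy]-1-[(triethylsilyl)oxy]propyl}-2-(prop-1-en-2-yl)cyclopentan-1-ol | C=C(C)[C@H]1CC[C@H]([C@H](O[Si](CC)(CC)CC)CCOCc2ccc(OC)cc2)[C@H]1O | intermediate
14 | tert-butyl({(1S,2R,5R)-5-{(1R)-3-[(4-methoxybenzyl)oxy]-1-[(triethylsilyl)oxy]propyl}-2-(prop-1-en-2-yl)cyclopentyl}oxy)dimethylsilane | C=C(C)[C@H]1CC[C@H]([C@H](O[Si](CC)(CC)CC)CCOCc2ccc(OC)cc2)[C@H]1O[Si](C)(C)C(C)(C)C | intermediate (not isolated)
15 | (1R)-1-[(1R,2S,3R)-2-{[tert-butyl(dimethyl)silyl]oxy}-3-(prop-1-en-2-yl)cyclopentyl]-3-[(4-methoxybenzyl)oxy]propan-1-ol | C=C(C)[C@H]1CC[C@H]([C@H](O)CCOCc2ccc(OC)cc2)[C@H]1O[Si](C)(C)C(C)(C)C | intermediate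
16 | prop-2-yn-1-ol | C#CCO | starting material
17 | tert-butyldimethyl(prop-2-yn-1-yloxy)silane | C#CCO[Si](C)(C)C(C)(C)C | intermediate
18 | oxirane | C1CO1 | starting material
19 | 5-[(tert-butyldimethylsilyl)oxy]pent-3-yn-1-ol | OCCC#CCO[Si](C)(C)C(C)(C)C | intermediate
20 | tert-butyl[(5-iodopent-2-yn-1-yl)oxy]dimethylsilane | ICCC#CCO[Si](C)(C)C(C)(C)C | intermediate
21 | 1,8-bis[(tert-butyldimethylsilyl)oxy]octa-2,6-diyne | CC(C)(C)[Si](C)(C)OCC#CCCC#CCO[Si](C)(C)C(C)(C)C | intermediate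
22 | 1,8-dibromoocta-2,6-diyne | BrCC#CCCC#CCBr | intermediate
23 | 1,8-bis{(1R)-1-[(1R,2S,3R)-2-{[tert-butyl(dimethyl)silyl]oxy}-3-(prop-1-en-2-yl)cyclopentyl]-3-[(4-methoxybenzyl)oxy]propoxy}octa-2,6-diyne | C=C(C)[C@H]1CC[C@H]([C@H](OCC#CCCC#CCO[C@H](CCOCc2ccc(OC)cc2)[C@H]3CC[C@H](C(=C)C)[C@@H]3O[Si](C)(C)C(C)(C)C)CCOCc4ccc(OC)cc4)[C@H]1O[Si](C)(C)C(C)(C)C | intermediate
24 | 3,3'-[octa-2,6-diyne-1,8-diylbis(oxy)]bis{(3R)-3-[(1R,2S,3R)-2-{[tert-butyl(dimethyl)silyl]oxy}-3-(prop-1-en-2-yl)cyclopentyl]propan-1-ol} | C=C(C)[C@H]1CC[C@H]([C@H](OCC#CCCC#CCO[C@H](CCO)[C@H]3CC[C@H](C(=C)C)[C@@H]3O[Si](C)(C)C(C)(C)C)CCO)[C@H]1O[Si](C)(C)C(C)(C)C | intermediate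
25 | 1,8-bis{(1R)-1-[(1R,2S,3R)-2-{[tert-butyl(dimethyl)silyl]oxy}-3-(prop-1-en-2-yl)cyclopentyl]-3-iodopropoxy}octa-2,6-diyne | C=C(C)[C@H]1CC[C@H]([C@H](OCC#CCCC#CCO[C@H](CCI)[C@H]3CC[C@H](C(=C)C)[C@@H]3O[Si](C)(C)C(C)(C)C)CCI)[C@H]1O[Si](C)(C)C(C)(C)C | intermediate
26 | (3Z,3'Z)-3,3'-(butane-1,4-diylidene)bis{(6R)-6-[(1R,2S,3R)-2-{[tert-butyl(dimethyl)silyl]oxy}-3-(prop-1-en-2-yl)cyclopentyl]oxane} | C=C(C)[C@H]1CC[C@H]([C@H]2CC/C(=C/CC/C=C3/CC[C@H]([C@H]4CC[C@H](C(=C)C)[C@@H]4O[Si](C)(C)C(C)(C)C)OC3)CO2)[C@H]1O[Si](C)(C)C(C)(C)C | intermediate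
27 | testudinariol A | C=C(C)[C@H]1CC[C@H]([C@H]2CC/C(=C/CC/C=C3/CC[C@H]([C@H]4CC[C@H](C(=C)C)[C@@H]4O)OC3)CO2)[C@H]1O | target

**Step count**

Total step count: 20.
Longest linear sequence: 13 steps (acrylonitrile to 27: steps 3–10 and 16–20). The side branches are steps 1–2 and steps 11–15.

**Three steps most likely to fail, each with a fallback**

Step 19 (the proposed new step). The likely failure modes are β-alkoxide elimination of the α-(alkoxymethyl)alkenylcopper to an allene, hydrocupration with the wrong regiochemistry, and simple reduction of the C–I bonds. The fallback uses established copper–boryl chemistry and sets out from 25. A copper-catalysed intramolecular alkylboration (CuCl/Xantphos 10 mol %, B2pin2 2.4 equiv, KOtBu 2.4 equiv, THF, 30 °C) adds boron and copper syn across each alkyne and closes both rings by alkylation at copper. This gives 26 carrying a pinacolboronate on each exocyclic alkene carbon, boron cis to ring C4, F1. Stereoretentive protodeboronation of F1 (AgF, MeOH/H2O/THF, 60 °C) then replaces boron by hydrogen and returns to the route at 26.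

Step 6 (alkylation of the dianion with an unactivated iodide that can eliminate to a vinylallene). The fallback sets out from 9 and builds the allene after a reliable allylation. The same dianion is alkylated with allyl bromide to give ethyl (2R,3R)-3-hydroxy-5-[(4-methoxybenzyl)oxy]-2-(prop-2-en-1-yl)pentanoate F2, which is silylated (TESCl, imidazole) to ethyl (2R,3R)-5-[(4-methoxybenzyl)oxy]-2-(prop-2-en-1-yl)-3-[(triethylsilyl)oxy]pentanoate F3. Hydroboration of the terminal alkene with 9-BBN gives the B-alkyl-9-borabicyclo[3.3.1]nonane adduct F4, which is oxidised in the same flask (NaBO3·4H2O) to ethyl (2R,3R)-2-(3-hydroxypropyl)-5-[(4-methoxybenzyl)oxy]-3-[(triethylsilyl)oxy]pentanoate F5. Dess–Martin oxidation gives ethyl (2R,3R)-5-[(4-methoxybenzyl)oxy]-2-(3-oxopropyl)-3-[(triethylsilyl)oxy]pentanoate F6, and Ohira–Bestmann homologation (dimethyl (1-diazo-2-oxopropyl)phosphonate, K2CO3, EtOH) gives ethyl (2R,3R)-2-(but-3-yn-1-yl)-5-[(4-methoxybenzyl)oxy]-3-[(triethylsilyl)oxy]pentanoate F7. Crabbé homologation of F7 ((CH2O)n, CuI, Cy2NH, dioxane, reflux) returns to the route at 11.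

Step 16 (double O-alkylation of a hindered secondary alkoxide; risk of base-induced TBS migration between the two oxygens and of base-induced isomerisation of the skipped diyne). The fallback is a base-free, acid-catalysed etherification that sets out from 21 and 15. Desilylation of 21 (TBAF, THF) gives octa-2,6-diyne-1,8-diol F8. Cl3CCN with catalytic DBU converts F8 into octa-2,6-diyne-1,8-diyl bis(2,2,2-trichloroacetimidate) F9. Alcohol 15 (2.2 equiv) is then alkylated by F9 under TfOH catalysis (5 mol %, CH2Cl2/cyclohexane, 0 °C), which returns to the route at 23.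

**Further compounds**

F1 | step 19 | 26 bearing a 4,4,5,5-tetramethyl-1,3,2-dioxaborolan-2-yl group on each exocyclic alkene carbon (boron cis to ring C4) | C=C(C)[C@H]1CC[C@H]([C@H]2CC/C(=C(/CC/C(B5OC(C)(C)C(C)(C)O5)=C3/CC[C@H]([C@H]4CC[C@H](C(=C)C)[C@@H]4O[Si](C)(C)C(C)(C)C)OC3)B6OC(C)(C)C(C)(C)O6)CO2)[C@H]1O[Si](C)(C)C(C)(C)C
F2 | step 6 | ethyl (2R,3R)-3-hydroxy-5-[(4-methoxybenzyl)oxy]-2-(prop-2-en-1-yl)pentanoate | C=CC[C@H]([C@H](O)CCOCc1ccc(OC)cc1)C(=O)OCC
F3 | step 6 | ethyl (2R,3R)-5-[(4-methoxybenzyl)oxy]-2-(prop-2-en-1-yl)-3-[(triethylsilyl)oxy]pentanoate | C=CC[C@H]([C@H](O[Si](CC)(CC)CC)CCOCc1ccc(OC)cc1)C(=O)OCC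
F4 | step 6 | ethyl (2R,3R)-2-[3-(9-borabicyclo[3.3.1]nonan-9-yl)propyl]-5-[(4-methoxybenzyl)oxy]-3-[(triethylsilyl)oxy]pentanoate | B1(C2CCCC1CCC2)CCC[C@H]([C@H](O[Si](CC)(CC)CC)CCOCc3ccc(OC)cc3)C(=O)OCC
F5 | step 6 | ethyl (2R,3R)-2-(3-hydroxypropyl)-5-[(4-methoxybenzyl)oxy]-3-[(triethylsilyl)oxy]pentanoate | OCCC[C@H]([C@H](O[Si](CC)(CC)CC)CCOCc1ccc(OC)cc1)C(=O)OCC
F6 | step 6 | ethyl (2R,3R)-5-[(4-methoxybenzyl)oxy]-2-(3-oxopropyl)-3-[(triethylsilyl)oxy]pentanoate | O=CCC[C@H]([C@H](O[Si](CC)(CC)CC)CCOCc1ccc(OC)cc1)C(=O)OCC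
F7 | step 6 | ethyl (2R,3R)-2-(but-3-yn-1-yl)-5-[(4-methoxybenzyl)oxy]-3-[(triethylsilyl)oxy]pentanoate | C#CCC[C@H]([C@H](O[Si](CC)(CC)CC)CCOCc1ccc(OC)cc1)C(=O)OCC
F8 | step 16 | octa-2,6-diyne-1,8-diol | OCC#CCCC#CCO
F9 | step 16 | octa-2,6-diyne-1,8-diyl bis(2,2,2-trichloroacetimidate) | ClC(Cl)(Cl)C(=N)OCC#CCCC#CCOC(=N)C(Cl)(Cl)Cl
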